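**Plan**

1. Numbering (labdane type): ring A = C1–C5/C10, ring B = C5–C10, C17 = methyl on C8, C18 = 4α-carbon (CHO), C19 = 4β-methyl, C20 = methyl on C10, side chain C11–C15, butenolide C2'–C5'; α = face opposite to C20. Cuts: C15–C5' (vinylogous aldol), C13=C14 (olefination), the C7 methylene out of ring B, C9–C11 and C4–C18 (conjugate additions), C4–C5 (aldol condensation), C10–C20 (conjugate methylation).
2. Enabling feature: in ring B the CH2 C7 lies between the C6 carbinol and the oxygenated, methyl-bearing C8, so ring B is the hydrated and reduced form of the enone C6(=O)–C7H=C8(CH3). C7 can therefore be added as a carbene to the C6=C8 silyl enol ether of a hydrindanone (five-membered ring C5–C6–C8–C9–C10), and the strained C6–C8 cyclopropane bond then cut oxidatively.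
3. Forward order: cyclopentenone (future C5, C6, C8, C9, C10) → quaternary C10 → ring A by aldol condensation, C4 by vinylcopper addition (vinyl = masked C18 aldehyde) → 2-methylcyclopentenone → side chain on C9 with silyl enol ether → cyclopropane → six-membered ring B (enone) → C8–OH via epoxide, C6–OH by reduction → C18 lactone → enal → butenolide.
4. Stereochemistry: C10 from a chiral Cu–NHC catalyst; C4 by addition anti to C20; C9 by addition to the convex face of the cis-hydrindenone; C5 by equilibration to the trans-decalin in the key step; C8 by α-face epoxidation; C6 by dissolving-metal reduction (equatorial OH); C15/C5' by a catalyst-controlled vinylogous Mukaiyama aldol.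

Key step: step 9

Remark: the target is drawn as the open 6α-hydroxy-18-aldehyde; this form and its 6α,18-lactol ring tautomer are taken to interconvert freely, so 24 is drawn as the lactol and 28 in the open form as given; C5 in 9–16 and the cyclopropane carbons of 15 are left undefined in the SMILES because all these isomers converge in step 9.

**Route**

Step 1
Reactants: 1 3-ethoxycyclopent-2-en-1-one; 2 2-(3-chloropropyl)-2-methyl-1,3-dioxolane
Product: 5 3-[3-(2-methyl-1,3-dioxolan-2-yl)propyl]cyclopent-2-en-1-one, via Grignard reagent 3 (not isolated), via carbinol adduct 4 (not isolated)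
Conditions: 2, Mg, BrCH2CH2Br (cat.), THF, reflux; then 1, THF, 0 °C → rt; 0.5 M aq. HCl, 0 °C
Reagents that add atoms: water, O
Why: Stork–Danheiser sequence: 1,2-addition of the Grignard reagent to the vinylogous ester and acid-induced loss of ethanol from the carbinol give the transposed 3-alkylcyclopentenone, the dioxolane surviving the brief cold acid; no stereocentre is formed.

Step 2
Reactants: 5 3-[3-(2-methyl-1,3-dioxolan-2-yl)propyl]cyclopent-2-en-1-one
Product: 6 (R)-3-methyl-3-[3-(2-methyl-1,3-dioxolan-2-yl)propyl]cyclopentan-1-one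
Conditions: Me3Al, Cu(OTf)2 (5 mol%), chiral sulfonate-bearing NHC–Ag complex (2.5 mol%), THF, −78 °C
Reagents that add atoms: trimethylaluminium, C[Al](C)C
Why: Copper-catalysed asymmetric conjugate addition of an alkylaluminium to a β-substituted cyclopentenone, a reaction type established for quaternary carbons in five-membered enones; the chiral NHC–Cu complex (enantiomer chosen to give the R centre) sets the future C10.

Step 3
Reactants: 6 (R)-3-methyl-3-[3-(2-methyl-1,3-dioxolan-2-yl)propyl]cyclopentan-1-one
Product: 8 (3aR)-3a,7-dimethyl-2,3,3a,4,5,6-hexahydro-1H-inden-1-one, via diketone 7 (not isolated)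
Conditions: 1 M HCl, THF, rt; then KOH, MeOH, 65 °C
Reagents that add atoms: none
Why: Acid hydrolysis of the dioxolane followed by base-mediated intramolecular aldol condensation (6-(enolexo)-exo-trig attack of the C5 enolate on the methyl ketone, then dehydration) forms ring A as the fused, fully substituted enone, the only aldol product that can dehydrate; the C10 centre is untouched.

Step 4
Reactants: 8 (3aR)-3a,7-dimethyl-2,3,3a,4,5,6-hexahydro-1H-inden-1-one
Product: 9 4α-vinyl-4β-methyl hydrindanone
Conditions: CH2=CHMgBr, CuBr·SMe2 (1.2 equiv), BF3·OEt2, THF, −78 → −40 °C; aq. NH4Cl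
Reagents that add atoms: vinylmagnesium bromide, C=C[Mg]Br
Why: Conjugate addition of a BF3-activated vinylcopper reagent to the s-cis β,β-disubstituted enone; the reagent should attack C4 on the face opposite to the pseudoaxial C10 methyl (1,3-diaxial clash on the other face), placing vinyl (the future C18 aldehyde) α and leaving the methyl β, while C5 is left open because it is corrected in step 9.

Step 5
Reactants: 9 4α-vinyl-4β-methyl hydrindanone
Product: 10 8-methyl hydrindanone
Conditions: LDA, THF, −78 °C; MeI, −78 → 0 °C
Reagents that add atoms: iodomethane, CI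
Why: Kinetic enolate alkylation: LDA removes a proton from the unhindered C8 methylene (C5–H is flanked by two quaternary carbons) and iodomethane gives the 8-methyl ketone as an inconsequential epimer mixture, C8 becoming sp2 in the next step.

Step 6
Reactants: 10 8-methyl hydrindanone
Product: 11 2-methylcyclopentenone-fused hydrindenone
Conditions: IBX, DMSO/fluorobenzene, 75 °C
Reagents that add atoms: none
Why: IBX-mediated α,β-dehydrogenation of a ketone; only C8–C9 can be desaturated because C5 has no β-hydrogen, and the ring-fusion hydrogen at C5 settles in the more stable, presumably cis-fused form.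

Step 7
Reactants: 11 2-methylcyclopentenone-fused hydrindenone; 12 2-(2-bromoethyl)-2-methyl-1,3-dioxolane
Product: 14 C6-trimethylsilyl enol ether bearing the 9β side chain, via Grignard reagent 13 (not isolated)
Conditions: 12, Mg, THF, 25 °C; then CuBr·SMe2 (20 mol%), TMSCl, HMPA, THF, −78 °C, 11; Et3N quench
Reagents that add atoms: chlorotrimethylsilane, C[Si](C)(C)Cl
Why: Copper-catalysed, TMSCl-accelerated conjugate addition of a Grignard reagent with O-silylation of the enolate; the nucleophile is expected to add to C9 on the convex face of the cis-fused hydrindenone (the face carrying C5–H and the C10 methyl), giving the side chain cis to that methyl (9β), and the enolate is trapped regiospecifically as the C6=C8 silyl enol ether.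

Step 8
Reactants: 14 C6-trimethylsilyl enol ether bearing the 9β side chain
Product: 15 siloxycyclopropane
Conditions: Et2Zn, CH2I2, CH2Cl2, 0 °C → rt
Reagents that add atoms: diiodomethane, ICI
Why: Simmons–Smith cyclopropanation (Furukawa variant): the zinc carbenoid adds to the electron-rich silyl enol ether far faster than to the hindered monosubstituted vinyl group, and the face of addition does not matter because C6 and C8 become sp2 in step 9.

Step 9
Reactants: 15 siloxycyclopropane
Product: 17 trans-fused Δ7-en-6-one, via β-chloro ketone 16 (not isolated)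
Conditions: FeCl3 (2.2 equiv), pyridine (1 equiv), DMF, 0 °C → rt; then NaOAc, MeOH, 65 °C; DBU (cat.), rt
Reagents that add atoms: none
Why: One-electron oxidation of the siloxycyclopropane by Fe(III) gives a cyclopropyloxy radical that undergoes β-scission of the shared C6–C8 bond, because this cleavage gives the tertiary C8 radical next to the new C6 ketone (the alternative C6–C7 scission would give a primary radical), so the cyclopentane C5–C6–C8–C9–C10 becomes the six-membered ring B with C7 inserted, driven by release of cyclopropane strain. Chlorine transfer from a second FeCl3 traps the radical as β-chloro ketone 16, and acetate then removes the acidic H7 and expels chloride (E1cB) to give only the conjugated Δ7-enone. The closest known reaction is the Ito–Saegusa ring enlargement of 1-siloxybicyclo[n.1.0]alkanes to 2-cycloalkenones. No ring is closed by a new bond: ring B arises by scission of the zero bridge of the bicyclo[3.1.0]hexane, a one-carbon ring expansion. The only new stereocentre, C5, is under thermodynamic control, epimerising through its enol under DBU to the trans-decalin (5α-H), so both C5 epimers and both cyclopropane diastereomers of 15 converge on one product. The vinyl group and the ketal take no part, and pyridine buffering with a non-acidic work-up keeps the ketal intact.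

Step 10
Reactants: 17 trans-fused Δ7-en-6-one
Product: 18 7α,8α-epoxy-6-ketone
Conditions: 30% H2O2, aq. NaOH, MeOH, 0 °C → rt
Reagents that add atoms: hydrogen peroxide, OO
Why: Weitz–Scheffer epoxidation: hydroperoxide anion should add to C8 from the α face, anti to the axial C10 methyl and to the 9β side chain, so the epoxide oxygen, and hence the C8 oxygen of the target, is α.

Step 11
Reactants: 18 7α,8α-epoxy-6-ketone
Product: 19 8α-hydroxy-6-ketone
Conditions: SmI2 (2.2 equiv), THF/MeOH, −90 °C
Reagents that add atoms: none
Why: Samarium diiodide reduction of an α,β-epoxy ketone: the ketyl expels the Cα–O bond at C7 and leaves the C8–O bond untouched, giving the 8α tertiary alcohol with the methyl β (axial) without the retro-aldol risk of basic conditions.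

Step 12
Reactants: 19 8α-hydroxy-6-ketone
Product: 20 6α,8α-diol
Conditions: Li, NH3(l)/THF, t-BuOH, −78 °C; NH4Cl
Reagents that add atoms: none
Why: Dissolving-metal reduction of a hindered cyclohexanone gives the thermodynamically preferred equatorial alcohol (6α), since an axial 6β-oxygen would be syn-diaxial to the C19 and C20 methyls, whereas hydride reagents attacking from the open α face would give the 6β epimer; the isolated vinyl group and the ketal are inert.

Step 13
Reactants: 20 6α,8α-diol
Product: 22 keto lactone (18→6α-olide), via lactol 21 (not isolated)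
Conditions: O3, CH2Cl2/MeOH, −78 °C; Me2S; then Jones reagent (CrO3, aq. H2SO4), acetone, 0 °C
Reagents that add atoms: ozone, [O-][O+]=O; water, O
Why: Ozonolysis of the vinyl group gives the C18 aldehyde, which closes with the neighbouring equatorial 6α-hydroxyl to the lactol; Jones oxidation turns the lactol into the γ-lactone and its aqueous acid removes the dioxolane, so C18 is stored at an oxidation level that tolerates the olefination.

Step 14
Reactants: 22 keto lactone (18→6α-olide)
Product: 23 (E)-α,β-unsaturated Weinreb amide
Conditions: (EtO)2P(O)CH2C(O)N(OMe)Me, NaH, THF, 0 → 60 °C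
Reagents that add atoms: diethyl [2-(methoxy(methyl)amino)-2-oxoethyl]phosphonate, CCOP(=O)(OCC)CC(=O)N(C)OC
Why: Horner–Wadsworth–Emmons olefination of the methyl ketone with a Weinreb-amide phosphonate should give mainly the (E)-trisubstituted alkene (amide trans to the chain), the minor Z isomer being removed by chromatography; the lactone has no α-hydrogen and the tertiary alkoxide is a bystander.

Step 15
Reactants: 23 (E)-α,β-unsaturated Weinreb amide
Product: 24 (E)-enal lactol
Conditions: DIBAL-H (4 equiv), CH2Cl2, −78 °C; Rochelle salt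
Reagents that add atoms: none
Why: DIBAL-H reduces the Weinreb amide to the enal through its stable chelated tetrahedral intermediate and the γ-lactone to the lactol (the masked C18 aldehyde) at −78 °C, so both carbonyls reach the aldehyde level in one operation.

Step 16
Reactants: 25 4-methylfuran-2(5H)-one
Product: 26 4-methyl-2-(trimethylsilyloxy)furan
Conditions: TMSOTf, Et3N, Et2O, 0 °C
Reagents that add atoms: trimethylsilyl trifluoromethanesulfonate, C[Si](C)(C)OS(=O)(=O)C(F)(F)F
Why: Silylation of the butenolide dienolate gives the 2-silyloxyfuran, the standard nucleophile for vinylogous Mukaiyama aldol reactions.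

Step 17
Reactants: 24 (E)-enal lactol; 26 4-methyl-2-(trimethylsilyloxy)furan
Product: 28 target CNP0112578.1, via silyl ether 27 (not isolated)
Conditions: Ti(OiPr)4/(R)-BINOL (20 mol%), Et2O, −20 °C; then 1 M HCl, THF, 0 °C
Reagents that add atoms: none
Why: Vinylogous Mukaiyama aldol reaction catalysed by a BINOL–titanium(IV) complex: the silyloxyfuran adds through C5' to the enal carbonyl, such additions favour the 5,1'-threo (like) relationship required here, and the catalyst enantiomer (assumed (R)-BINOL, otherwise its antipode) should set the (S,S) sense independently of the remote core; acidic work-up removes the silyl ether.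

**Compound list**

1 | 3-ethoxycyclopent-2-en-1-one | CCOC1=CC(=O)CC1 | starting material
2 | 2-(3-chloropropyl)-2-methyl-1,3-dioxolane | CC1(CCCCl)OCCO1 | starting material
3 | [3-(2-methyl-1,3-dioxolan-2-yl)propyl]magnesium chloride | CC1(CCC[Mg]Cl)OCCO1 | intermediate
4 | 3-ethoxy-1-[3-(2-methyl-1,3-dioxolan-2-yl)propyl]cyclopent-2-en-1-ol (1,2-adduct, formed as its magnesium alkoxide) | CCOC1=CC(O)(CCCC2(C)OCCO2)CC1 | intermediate
5 | 3-[3-(2-methyl-1,3-dioxolan-2-yl)propyl]cyclopent-2-en-1-one | O=C1C=C(CCCC2(C)OCCO2)CC1 | intermediate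
6 | (R)-3-methyl-3-[3-(2-methyl-1,3-dioxolan-2-yl)propyl]cyclopentan-1-one | O=C1C[C@](C)(CCCC2(C)OCCO2)CC1 | intermediate
7 | (R)-3-methyl-3-(4-oxopentyl)cyclopentan-1-one | O=C1C[C@](C)(CCCC(C)=O)CC1 | intermediate
8 | (3aR)-3a,7-dimethyl-2,3,3a,4,5,6-hexahydro-1H-inden-1-one (ring A closed; enone C6(=O)–C5=C4; C10 quaternary) | O=C1CC[C@@]2(C)CCCC(C)=C12 | intermediate
9 | 7-ethenyl-3a,7-dimethyloctahydro-1H-inden-1-one: C6 ketone, 4α-vinyl (trans to the C10 methyl), 4β-methyl, C5 epimers | O=C1CC[C@@]2(C)CCC[C@@](C)(C=C)C12 | intermediate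
10 | 2-methyl derivative of 9 (methyl on C8; C8 and C5 epimers) | O=C1C(C)C[C@@]2(C)CCC[C@@](C)(C=C)C12 | intermediate
11 | 7-ethenyl-2,3a,7-trimethyl-3a,4,5,6,7,7a-hexahydro-1H-inden-1-one: enone C6(=O)–C8(CH3)=C9H, 4α-vinyl, C5–H mainly cis to the C10 methyl | O=C1C(C)=C[C@@]2(C)CCC[C@@](C)(C=C)C12 | intermediate
12 | 2-(2-bromoethyl)-2-methyl-1,3-dioxolane | CC1(CCBr)OCCO1 | starting material
13 | [2-(2-methyl-1,3-dioxolan-2-yl)ethyl]magnesium bromide | CC1(CC[Mg]Br)OCCO1 | intermediate
14 | hydrindene silyl enol ether: C6–OSiMe3, C6=C8, C8–CH3, C9 bearing β-CH2CH2C(OCH2CH2O)CH3 (cis to the C10 methyl, 9α-H), 4α-vinyl, 4β-methyl | CC1(CC[C@@H]2[C@@]3(C)CCC[C@@](C)(C=C)C3C(O[Si](C)(C)C)=C2C)OCCO1 | intermediate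
15 | siloxycyclopropane: C7 methylene bridging C6 (OSiMe3) and C8 (CH3) of 14, both cyclopropane faces | CC1(CC[C@@H]2[C@@]3(C)CCC[C@@](C)(C=C)C3C4(O[Si](C)(C)C)CC24C)OCCO1 | intermediate
16 | 8-chloro-6-ketone of the ring-expanded decalin (C5 and C8 epimers) | CC1(CC[C@@H]2[C@@]3(C)CCC[C@@](C)(C=C)C3C(=O)CC2(C)Cl)OCCO1 | intermediate
17 | trans-decal-7-en-6-one: 5α-H, 8-methyl, 9β-[2-(2-methyl-1,3-dioxolan-2-yl)ethyl], 10β-methyl, 4α-vinyl, 4β-methyl | CC1(CC[C@@H]2[C@@]3(C)CCC[C@@](C)(C=C)[C@@H]3C(=O)C=C2C)OCCO1 | intermediate
18 | 7α,8α-epoxide of 17 (6-ketone retained) | CC1(CC[C@@H]2[C@@]3(C)CCC[C@@](C)(C=C)[C@@H]3C(=O)[C@H]4O[C@@]24C)OCCO1 | intermediate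
19 | 8α-hydroxy-8β-methyl-6-ketone (other centres as in 17) | CC1(CC[C@@H]2[C@@]3(C)CCC[C@@](C)(C=C)[C@@H]3C(=O)C[C@@]2(C)O)OCCO1 | intermediate
20 | 6α,8α-diol (6α-OH equatorial; 4α-vinyl; side-chain ketal) | CC1(CC[C@@H]2[C@@]3(C)CCC[C@@](C)(C=C)[C@@H]3[C@@H](O)C[C@@]2(C)O)OCCO1 | intermediate
21 | 6α,18-lactol (cyclic hemiacetal of the C18 aldehyde with 6α-OH; anomers), 8α-OH, side-chain ketal | CC1(CC[C@@H]2[C@@]3(C)CCC[C@@]4(C)C(O)O[C@H]([C@H]34)C[C@@]2(C)O)OCCO1 | intermediate
22 | 18→6α γ-lactone with 8α-OH and 9β-(3-oxobutyl) side chain | CC(=O)CC[C@@H]1[C@@]2(C)CCC[C@@]3(C)C(=O)O[C@H]([C@H]23)C[C@@]1(C)O | intermediate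
23 | (E)-N-methoxy-N-methyl enamide at C13=C14 (C15 amide), lactone and 8α-OH as in 22 | CON(C)C(=O)/C=C(\C)CC[C@@H]1[C@@]2(C)CCC[C@@]3(C)C(=O)O[C@H]([C@H]23)C[C@@]1(C)O | intermediate
24 | (E)-C15 enal with 6α,18-lactol and 8α-OH | O=C/C=C(\C)CC[C@@H]1[C@@]2(C)CCC[C@@]3(C)C(O)O[C@H]([C@H]23)C[C@@]1(C)O | intermediate
25 | 4-methylfuran-2(5H)-one | CC1=CC(=O)OC1 | starting material
26 | 4-methyl-2-(trimethylsilyloxy)furan | Cc1coc(O[Si](C)(C)C)c1 | intermediate
27 | 15-O-trimethylsilyl ether of the aldol adduct (lactol form) | CC1=CC(=O)O[C@@H]1[C@@H](O[Si](C)(C)C)/C=C(\C)CC[C@@H]1[C@@]2(C)CCC[C@@]3(C)C(O)O[C@H]([C@H]23)C[C@@]1(C)O | intermediate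
28 | target CNP0112578.1 (open hydroxy aldehyde form) | CC1=CC(=O)O[C@@H]1[C@@H](O)/C=C(\C)CC[C@@H]1[C@@]2(C)CCC[C@@](C)(C=O)[C@@H]2[C@@H](O)C[C@@]1(C)O | target

**Step count**

Total steps: 17. Longest linear sequence: 16 (steps 1–15 and 17; step 16 is a one-step side branch).

**Steps most likely to fail**

Step 7. The organocopper reagent may attack the wrong face of C9 (anti to the C10 methyl), or add sluggishly to the hindered α-methyl enone. The fallback sets out from 11. If the chain enters on the α face, the resulting 9-epimeric silyl enol ether F1 is oxidised (Saegusa–Ito conditions: Pd(OAc)2, DMSO, O2) to the tetrasubstituted enone F2, in which C9 is planar again. Conjugate reduction with Stryker's reagent then brings hydride, instead of carbon, to that same accessible face and gives the 9β-chain ketone F3. TMSOTf/Et3N converts it into the more substituted silyl enol ether, and the route is rejoined at 14.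

Step 4. The vinylcopper reagent may react slowly or by 1,2-addition at the tetrasubstituted β-carbon, or lose facial selectivity. The fallback sets out from 8. Conjugate alkynylation with diethyl(trimethylsilylethynyl)aluminium, whose cyclic transfer needs the s-cis enone present here, should give the silylalkynyl ketone F4. K2CO3/MeOH removes silicon to give the ethynyl ketone F5, and Lindlar semi-hydrogenation returns to 9.

Step 17. Catalyst control over the two new centres may be insufficient, and the free lactol may divert the Lewis acid and the silyloxyfuran (ring opening to the C18 aldehyde or ionisation at C18). The fallback sets out from 24. PPTS/MeOH masks the lactol as the methyl acetal F6. Butenolide 25 itself is then added in a direct vinylogous aldol reaction under a chiral bifunctional amine–squaramide catalyst (no Lewis acid, no silyl dienolate) to give the acetal adduct F7. AcOH/THF/H2O unmasks the lactol and returns to 28.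

Further compounds
F1 | step 7 | 9-epimer of silyl enol ether 14 (side chain α) | CC1(CC[C@H]2[C@@]3(C)CCC[C@@](C)(C=C)C3C(O[Si](C)(C)C)=C2C)OCCO1
F2 | step 7 | tetrasubstituted enone C6(=O)–C8(CH3)=C9(side chain) | CC1(CCC2=C(C)C(=O)C3[C@](C)(C=C)CCC[C@]23C)OCCO1
F3 | step 7 | 9β-side-chain ketone (9α-H; C8 and C5 epimers) | CC1(CC[C@H]2C(C)C(=O)C3[C@](C)(C=C)CCC[C@]23C)OCCO1
F4 | step 4 | 4α-(trimethylsilylethynyl) analogue of 9 | O=C1CC[C@@]2(C)CCC[C@@](C)(C#C[Si](C)(C)C)C12
F5 | step 4 | 4α-ethynyl analogue of 9 | O=C1CC[C@@]2(C)CCC[C@@](C)(C#C)C12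
F6 | step 17 | methyl acetal of enal lactol 24 | O=C/C=C(\C)CC[C@@H]1[C@@]2(C)CCC[C@@]3(C)C(OC)O[C@H]([C@H]23)C[C@@]1(C)O
F7 | step 17 | methyl acetal of the target lactol | CC1=CC(=O)O[C@@H]1[C@@H](O)/C=C(\C)CC[C@@H]1[C@@]2(C)CCC[C@@]3(C)C(OC)O[C@H]([C@H]23)C[C@@]1(C)O
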